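**Strategy.** The route rests on closing the cyclopentane at the bond between the methyl-bearing quaternary fusion carbon (C-6) and the acetoxy-bearing CH of the five-membered ring (C-7) by an intramolecular aldol addition. The enolate of an acyclic methyl ketone (carbonyl = C-5, the later CH–OAc of the seven-membered ring) attacks the C-7 aldehyde and sets C-6, C-7 and the C-5/C-7 1,3-dioxygen pattern in one operation. The keto aldehyde is unravelled by glycol cleavage from a cyclohexanediol made from 4-isopropylphenol by dearomatisation and enantioselective desymmetrisation. Ring-closing metathesis then adds the seven-membered ring trans to the cyclopentane.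

Key step: step 10

**Remarks**
- Atom labels used throughout (carbocycle of the target): C-1 = CH–O-angelate, C-2 = CH2, C-3 = methylated epoxide carbon, C-4 = epoxide CH, C-5 = CH–OAc of the seven-membered ring, C-6 = quaternary fusion carbon, C-7 = CH–OAc of the cyclopentane, C-8 = CH2, C-9 = C(OH)iPr, C-10 = fusion CH. In these labels the target is 1S,3R,4S,5S,6R,7S,9R,10S.
- The cyclopentane is made before the seven-membered ring on purpose: an aldol onto a preformed cycloheptenone is expected to give the cis-fused bicycle.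
- C-6 in compounds 6–14 and C-5/C-7 in 12–13 are drawn as the expected major epimers. These centres are erased in steps 9 and 10, so their configuration does not matter.
- The sense of induction in steps 2 and 5 is assumed from the usual models for these reagents.

**Step 1**
Reactants: 1 4-isopropylphenol
Product: 3 4-hydroxy-4-isopropylcyclohexa-2,5-dien-1-one, via hydroperoxy dienone 2 (not isolated)
Conditions: KHSO5 (as 2KHSO5·KHSO4·K2SO4), NaHCO3, MeCN/H2O, rt; then Me2S
Reagents that add atoms: potassium peroxymonosulfate [K+].[O-]S(=O)(=O)OO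
Why: Singlet oxygen generated from the peroxymonosulfate adds para to the phenolate (oxidative dearomatisation) and the hydroperoxide is reduced in the same flask to the achiral p-quinol; no stereocentre is formed.

**Step 2**
Reactants: 3 4-hydroxy-4-isopropylcyclohexa-2,5-dien-1-one
Product: 4 (4S,5S)-5-ethenyl-4-hydroxy-4-isopropylcyclohex-2-en-1-one
Conditions: CH2=CHBF3K (1.1 equiv), [Rh(cod)OH]2 (2.5 mol%), (S)-BINAP, dioxane/H2O, 50 °C
Reagents that add atoms: potassium vinyltrifluoroborate C=C[B-](F)(F)F.[K+]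
Why: Rhodium-catalysed asymmetric 1,4-addition (Hayashi–Miyaura) desymmetrises the dienone: the vinyl group should enter cis to the hydroxyl and trans to the isopropyl group while the ligand selects one enantiotopic enone, which sets C-9 and C-10.

**Step 3**
Reactants: 4 (4S,5S)-5-ethenyl-4-hydroxy-4-isopropylcyclohex-2-en-1-one
Product: 6 (4S,5R,6R)-5-ethenyl-4-hydroxy-6-methyl-4-isopropylcyclohex-2-en-1-one, via dilithium dienolate alkoxide 5 (not isolated)
Conditions: LiN(iPr)2 (2.2 equiv), THF, −78 °C; MeI, −78 → −30 °C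
Reagents that add atoms: iodomethane CI
Why: Enolate alkylation; the enone side has no α-hydrogen, so only C-6 is deprotonated and methylated (trans to vinyl expected), and the C-6 configuration is irrelevant because it is erased in step 10.

**Step 4**
Reactants: 6 (4S,5R,6R)-5-ethenyl-4-hydroxy-6-methyl-4-isopropylcyclohex-2-en-1-one
Product: 8 6-hydroxy-2-methyl-3-oxo-6-isopropylcyclohex-4-ene-1-carbaldehyde (CHO cis to OH), via ozonide 7 (not isolated)
Conditions: O3, CH2Cl2/MeOH, −78 °C (indicator end point); Me2S, −78 °C → rt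
Reagents that add atoms: ozone [O-][O+]=O
Why: Ozonolysis with reductive work-up; the electron-rich vinyl group is cleaved much faster than the enone double bond, and C-10 keeps its configuration because the all-equatorial aldehyde is also the thermodynamic epimer.

**Step 5**
Reactants: 8 6-hydroxy-2-methyl-3-oxo-6-isopropylcyclohex-4-ene-1-carbaldehyde
Product: 9 4-hydroxy-5-[(1S)-1-hydroxy-3-methylbut-3-en-1-yl]-6-methyl-4-isopropylcyclohex-2-en-1-one
Conditions: (−)-Ipc2B(CH2C(CH3)=CH2) [preformed from (+)-α-pinene], Et2O, −78 °C; then HOCH2CH2NH2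
Reagents that add atoms: (−)-B-(2-methylallyl)diisopinocampheylborane C=C(C)CB([C@@H]1C[C@@H]2C[C@@H](C2(C)C)[C@H]1C)[C@@H]1C[C@@H]2C[C@@H](C2(C)C)[C@H]1C
Why: Brown asymmetric methallylboration through a chair transition state; the reagent from (+)-α-pinene should deliver the methallyl group to the Si face and set C-1 as S (reagent control, mismatched with the Felkin bias of the aldehyde), while ketone and enone are untouched at −78 °C.

**Step 6**
Reactants: 9 4-hydroxy-5-[(1S)-1-hydroxy-3-methylbut-3-en-1-yl]-6-methyl-4-isopropylcyclohex-2-en-1-one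
Product: 10 bis(triethylsilyl) ether of 9 (C-1 and C-9 oxygens)
Conditions: Et3SiOTf, 2,6-lutidine, CH2Cl2, −78 → 0 °C
Reagents that add atoms: triethylsilyl trifluoromethanesulfonate CC[Si](CC)(CC)OS(=O)(=O)C(F)(F)F
Why: Silyl triflate silylation of the secondary and the hindered tertiary hydroxyl; the C-9 silyl ether removes a chelating site for step 10 and the C-1 ether keeps this oxygen apart from the later acetate positions.

**Step 7**
Reactants: 10 bis(triethylsilyl) ether of 9
Product: 12 2-hydroxy-6-methyl-5-[(1S)-3-methyl-1-(triethylsilyloxy)but-3-en-1-yl]-4-isopropyl-4-(triethylsilyloxy)cyclohexan-1-one, via lithium enolate 11 (not isolated)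
Conditions: Li[HB(sBu)3], THF, −78 °C; then 2-(phenylsulfonyl)-3-phenyloxaziridine, −78 °C
Reagents that add atoms: 2-(phenylsulfonyl)-3-phenyloxaziridine O=S(=O)(N1OC1c1ccccc1)c1ccccc1
Why: 1,4-Reduction of the enone by the bulky borohydride gives the C-5/C-7 enolate regiospecifically and its oxidation by the N-sulfonyloxaziridine (Davis hydroxylation) puts oxygen on C-7; the new centre is erased in step 9.

**Step 8**
Reactants: 12 2-hydroxy-6-methyl-5-[(1S)-3-methyl-1-(triethylsilyloxy)but-3-en-1-yl]-4-isopropyl-4-(triethylsilyloxy)cyclohexan-1-one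
Product: 13 1,6-dimethyl-5-[(1S)-3-methyl-1-(triethylsilyloxy)but-3-en-1-yl]-4-isopropyl-4-(triethylsilyloxy)cyclohexane-1,2-diol
Conditions: MeMgBr (4 equiv), THF, −78 → 0 °C
Reagents that add atoms: methylmagnesium bromide C[Mg]Br
Why: Chelation-assisted Grignard 1,2-addition to the α-hydroxy ketone installs the C-4 methyl group on C-5; the configuration of the tertiary carbinol is erased in step 9.

**Step 9**
Reactants: 13 1,6-dimethyl-5-[(1S)-3-methyl-1-(triethylsilyloxy)but-3-en-1-yl]-4-isopropyl-4-(triethylsilyloxy)cyclohexane-1,2-diol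
Product: 14 5-methyl-4-[(1S)-3-methyl-1-(triethylsilyloxy)but-3-en-1-yl]-6-oxo-3-isopropyl-3-(triethylsilyloxy)heptanal
Conditions: NaIO4, THF/pH 7 buffer, 0 °C
Reagents that add atoms: none
Why: Malaprade glycol cleavage of the only 1,2-diol opens the six-membered ring between C-5 and C-7 and unveils the methyl ketone and the aldehyde under neutral conditions.

**Step 10**
Reactants: 14 5-methyl-4-[(1S)-3-methyl-1-(triethylsilyloxy)but-3-en-1-yl]-6-oxo-3-isopropyl-3-(triethylsilyloxy)heptanal
Product: 15 1-[(1R,2S,4R,5S)-2-hydroxy-1-methyl-5-[(1S)-3-methyl-1-(triethylsilyloxy)but-3-en-1-yl]-4-isopropyl-4-(triethylsilyloxy)cyclopentyl]ethan-1-one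
Conditions: t-BuOLi (0.5 equiv), THF (0.005 M), −40 → −10 °C; AcOH quench at −40 °C
Reagents that add atoms: none
Why: Reversible deprotonation by the alkoxide equilibrates the ketone enolates, and the tetrasubstituted C-5/C-6 lithium enolate adds to the C-7 aldehyde through a lithium-bridged closed transition state (intramolecular aldol addition of a 1,6-keto aldehyde to a 2-acylcyclopentanol is the closest known reaction type). The cyclopentane closes in the 5-(enolexo)-exo-trig mode. C-6 is controlled by allylic 1,3-strain: H-10 eclipses the enolate plane, the C-9 tether reaches C-6 from one face and the C-1 branch occupies the other, so the acetyl group ends trans to the C-1 branch and cis to H-10. C-7 is controlled by the lithium chelate between enolate and aldehyde oxygens, which places the new hydroxyl cis to the acetyl group; the C-9 oxygen is silylated so that it cannot compete as a chelating site. The step needs the C-6 enolate to win over the C-4 and C-8 enolates: only C-6 can reach the aldehyde through a five-membered ring, attack of C-8 on the hindered C-5 ketone is reversible, and the product has no α-hydrogen at C-6 and cannot dehydrate.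

**Step 11**
Reactants: 15 1-[(1R,2S,4R,5S)-2-hydroxy-1-methyl-5-[(1S)-3-methyl-1-(triethylsilyloxy)but-3-en-1-yl]-4-isopropyl-4-(triethylsilyloxy)cyclopentyl]ethan-1-one
Product: 19 vinyl ketone (prop-2-en-1-one in place of the acetyl group of 15; C-7 hydroxyl as trimethylsilyl ether), via bis-TMS enol ether 16 (not isolated), via Mannich base 17 (not isolated), via methiodide 18 (not isolated)
Conditions: Me3SiOTf, Et3N, CH2Cl2, 0 °C; Me2N=CH2+ I−, rt; MeI, rt; aq. NaHCO3
Reagents that add atoms: trimethylsilyl trifluoromethanesulfonate C[Si](C)(C)OS(=O)(=O)C(F)(F)F; N,N-dimethylmethyleneiminium iodide C=[N+](C)C.[I-]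
Why: Mannich methylenation: the methyl ketone can enolise only toward C-4 (C-6 is quaternary), its silyl enol ether is aminomethylated by the iminium salt and Hofmann-type elimination of the quaternised amine gives the vinyl ketone, while the C-7 hydroxyl is masked as TMS ether against oxa-Michael addition.

**Step 12**
Reactants: 19 vinyl ketone
Product: 21 trans-fused hydroxy enone (C-5 ketone, C-3=C-4 olefin, free C-7 hydroxyl, C-1 and C-9 triethylsilyl ethers), via bicyclic TMS ether 20 (not isolated)
Conditions: second-generation Hoveyda–Grubbs catalyst (10 mol%), toluene, 80 °C; then PPTS, MeOH, 0 °C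
Reagents that add atoms: none
Why: Ring-closing metathesis between the vinyl ketone and the 1,1-disubstituted olefin closes the seven-membered ring as a trisubstituted enone; the two arms are trans on the cyclopentane, so the trans-fused hydroazulene forms without strain, and mild acid then removes only the TMS ether.

**Step 13**
Reactants: 21 trans-fused hydroxy enone
Product: 22 allylic 1,3-diol (C-5 hydroxyl cis to C-7 hydroxyl)
Conditions: Et2BOMe, NaBH4, THF/MeOH, −78 °C; AcOH, then MeOH co-evaporation
Reagents that add atoms: none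
Why: Narasaka–Prasad reduction: the boron chelate between the C-7 hydroxyl and the C-5 carbonyl is attacked by external hydride on its convex face (syn to the angular methyl), giving the 1,3-syn diol, that is the C-5 hydroxyl cis to the C-7 hydroxyl.

**Step 14**
Reactants: 22 allylic 1,3-diol
Product: 23 epoxy diol (C-3/C-4 epoxide cis to the C-5 hydroxyl)
Conditions: VO(acac)2 (5 mol%), t-BuOOH, CH2Cl2, 0 °C → rt
Reagents that add atoms: tert-butyl hydroperoxide CC(C)(C)OO
Why: Hydroxyl-directed vanadium-catalysed epoxidation of the cyclic allylic alcohol delivers oxygen to the face of the C-5 hydroxyl, setting C-3 and C-4 with the epoxide cis to the C-5 oxygen; no other olefin is present.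

**Step 15**
Reactants: 23 epoxy diol
Product: 24 C-5/C-7 diacetate
Conditions: Ac2O, DMAP, pyridine, CH2Cl2, rt
Reagents that add atoms: acetic anhydride CC(=O)OC(C)=O
Why: DMAP-catalysed acylation of the two free secondary hydroxyls (C-5 and C-7); the C-1 and C-9 oxygens are silylated.

**Step 16**
Reactants: 24 C-5/C-7 diacetate
Product: 25 diacetate diol (free C-1 and C-9 hydroxyls)
Conditions: HF·pyridine, pyridine, THF, 0 °C → rt
Reagents that add atoms: none
Why: Fluoride-mediated desilylation buffered with pyridine frees the C-1 and C-9 hydroxyls without opening the epoxide or moving the acetates (no acetate is 1,2 or cis-1,3 to a freed hydroxyl).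

**Step 17**
Reactants: 25 diacetate diol
Product: 26 target (C-1 angelate)
Conditions: angelic acid, 2,4,6-trichlorobenzoyl chloride, Et3N, toluene, rt; then 25, toluene, 75 °C
Reagents that add atoms: angelic acid C/C=C(/C)C(=O)O
Why: Yamaguchi-type esterification with the preformed mixed anhydride of angelic acid, run without DMAP to avoid Z to E isomerisation; only the secondary C-1 hydroxyl reacts, the tertiary C-9 hydroxyl is too hindered.

**Compound list**

1 | 4-isopropylphenol | CC(C)c1ccc(O)cc1 | starting material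
2 | 4-hydroperoxy-4-isopropylcyclohexa-2,5-dien-1-one | CC(C)C1(OO)C=CC(=O)C=C1 | intermediate (not isolated)
3 | 4-hydroxy-4-isopropylcyclohexa-2,5-dien-1-one | CC(C)C1(O)C=CC(=O)C=C1 | intermediate
4 | (4S,5S)-5-ethenyl-4-hydroxy-4-isopropylcyclohex-2-en-1-one (vinyl cis to OH) | O=C1C=C[C@@](O)(C(C)C)[C@H](C=C)C1 | intermediate
5 | dilithium dienolate alkoxide of 4 | [Li+].[Li+].[O-]C1C=C[C@@]([O-])(C(C)C)[C@H](C=C)C=1 | intermediate (not isolated)
6 | (4S,5R,6R)-5-ethenyl-4-hydroxy-6-methyl-4-isopropylcyclohex-2-en-1-one | O=C1C=C[C@@](O)(C(C)C)[C@H](C=C)[C@H]1C | intermediate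
7 | ozonide (1,2,4-trioxolane) of 6 | O=C1C=C[C@@](O)(C(C)C)[C@H](C2OCOO2)[C@H]1C | intermediate (not isolated)
8 | 6-hydroxy-2-methyl-3-oxo-6-isopropylcyclohex-4-ene-1-carbaldehyde (CHO cis to OH, trans to CH3) | O=C1C=C[C@@](O)(C(C)C)[C@H](C=O)[C@H]1C | intermediate
9 | 4-hydroxy-5-[(1S)-1-hydroxy-3-methylbut-3-en-1-yl]-6-methyl-4-isopropylcyclohex-2-en-1-one | O=C1C=C[C@@](O)(C(C)C)[C@H]([C@@H](O)CC(C)=C)[C@H]1C | intermediate
10 | bis(triethylsilyl) ether of 9 | O=C1C=C[C@@](O[Si](CC)(CC)CC)(C(C)C)[C@H]([C@@H](O[Si](CC)(CC)CC)CC(C)=C)[C@H]1C | intermediate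
11 | lithium enolate from 1,4-reduction of 10 | [Li+].[O-]C1=CC[C@@](O[Si](CC)(CC)CC)(C(C)C)[C@H]([C@@H](O[Si](CC)(CC)CC)CC(C)=C)[C@H]1C | intermediate (not isolated)
12 | 2-hydroxy-6-methyl-5-[(1S)-3-methyl-1-(triethylsilyloxy)but-3-en-1-yl]-4-isopropyl-4-(triethylsilyloxy)cyclohexan-1-one | O=C1[C@@H](O)C[C@@](O[Si](CC)(CC)CC)(C(C)C)[C@H]([C@@H](O[Si](CC)(CC)CC)CC(C)=C)[C@H]1C | intermediate
13 | 1,6-dimethyl-5-[(1S)-3-methyl-1-(triethylsilyloxy)but-3-en-1-yl]-4-isopropyl-4-(triethylsilyloxy)cyclohexane-1,2-diol | O[C@@]1(C)[C@@H](O)C[C@@](O[Si](CC)(CC)CC)(C(C)C)[C@H]([C@@H](O[Si](CC)(CC)CC)CC(C)=C)[C@H]1C | intermediate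
14 | 5-methyl-4-[(1S)-3-methyl-1-(triethylsilyloxy)but-3-en-1-yl]-6-oxo-3-isopropyl-3-(triethylsilyloxy)heptanal | CC(=O)[C@H](C)[C@@H]([C@@H](O[Si](CC)(CC)CC)CC(C)=C)[C@](O[Si](CC)(CC)CC)(C(C)C)CC=O | intermediate
15 | 1-[(1R,2S,4R,5S)-2-hydroxy-1-methyl-5-[(1S)-3-methyl-1-(triethylsilyloxy)but-3-en-1-yl]-4-isopropyl-4-(triethylsilyloxy)cyclopentyl]ethan-1-one (acetyl cis to OH, trans to the C-10 branch) | CC(=O)[C@@]1(C)[C@@H](O)C[C@@](O[Si](CC)(CC)CC)(C(C)C)[C@@H]1[C@@H](O[Si](CC)(CC)CC)CC(C)=C | intermediate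
16 | bis-TMS derivative of 15 (C-7 trimethylsilyl ether, C-5 trimethylsilyl enol ether) | C=C(O[Si](C)(C)C)[C@@]1(C)[C@@H](O[Si](C)(C)C)C[C@@](O[Si](CC)(CC)CC)(C(C)C)[C@@H]1[C@@H](O[Si](CC)(CC)CC)CC(C)=C | intermediate (not isolated)
17 | Mannich base (3-dimethylaminopropanoyl in place of acetyl, C-7 OTMS) | CN(C)CCC(=O)[C@@]1(C)[C@@H](O[Si](C)(C)C)C[C@@](O[Si](CC)(CC)CC)(C(C)C)[C@@H]1[C@@H](O[Si](CC)(CC)CC)CC(C)=C | intermediate (not isolated)
18 | methiodide of 17 | C[N+](C)(C)CCC(=O)[C@@]1(C)[C@@H](O[Si](C)(C)C)C[C@@](O[Si](CC)(CC)CC)(C(C)C)[C@@H]1[C@@H](O[Si](CC)(CC)CC)CC(C)=C.[I-] | intermediate (not isolated)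
19 | vinyl ketone (prop-2-enoyl on C-6, C-7 OTMS, C-1 and C-9 OTES) | C=CC(=O)[C@@]1(C)[C@@H](O[Si](C)(C)C)C[C@@](O[Si](CC)(CC)CC)(C(C)C)[C@@H]1[C@@H](O[Si](CC)(CC)CC)CC(C)=C | intermediate
20 | trans-fused bicyclic enone, C-7 OTMS | CC[Si](CC)(CC)O[C@H]1CC(C)=CC(=O)[C@@]2(C)[C@@H](O[Si](C)(C)C)C[C@@](O[Si](CC)(CC)CC)(C(C)C)[C@H]12 | intermediate (not isolated)
21 | trans-fused hydroxy enone (C-5 ketone, C-3=C-4, C-7 OH, C-1 and C-9 OTES) | CC[Si](CC)(CC)O[C@H]1CC(C)=CC(=O)[C@@]2(C)[C@@H](O)C[C@@](O[Si](CC)(CC)CC)(C(C)C)[C@H]12 | intermediate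
22 | allylic 1,3-diol (C-5 OH cis to C-7 OH, trans to the angular methyl) | CC[Si](CC)(CC)O[C@H]1CC(C)=C[C@@H](O)[C@@]2(C)[C@@H](O)C[C@@](O[Si](CC)(CC)CC)(C(C)C)[C@H]12 | intermediate
23 | epoxy diol (C-3/C-4 epoxide cis to C-5 OH) | CC[Si](CC)(CC)O[C@H]1C[C@@]2(C)O[C@H]2[C@@H](O)[C@@]2(C)[C@@H](O)C[C@@](O[Si](CC)(CC)CC)(C(C)C)[C@H]12 | intermediate
24 | C-5/C-7 diacetate, C-1 and C-9 OTES | CC[Si](CC)(CC)O[C@H]1C[C@@]2(C)O[C@H]2[C@@H](OC(C)=O)[C@@]2(C)[C@@H](OC(C)=O)C[C@@](O[Si](CC)(CC)CC)(C(C)C)[C@H]12 | intermediate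
25 | diacetate diol (free C-1 and C-9 hydroxyls) | O[C@H]1C[C@@]2(C)O[C@H]2[C@@H](OC(C)=O)[C@@]2(C)[C@@H](OC(C)=O)C[C@@](O)(C(C)C)[C@H]12 | intermediate
26 | CNP0170993.1 (C-5, C-7 diacetate, C-1 angelate, C-3/C-4 epoxide, C-9 tertiary alcohol) | C/C=C(/C)C(=O)O[C@H]1C[C@@]2(C)O[C@H]2[C@@H](OC(C)=O)[C@@]2(C)[C@@H](OC(C)=O)C[C@@](O)(C(C)C)[C@H]12 | target

**Step count.** Total: 17 steps. Longest linear sequence: 17 steps (fully linear from 1).

**Steps most likely to fail and fallbacks**

1. Step 10 (key aldol). The process at risk is enolate selection and reversibility: the aldehyde may enolise at C-8 and lose the β-silyloxy group, or retro-aldol equilibration may erode the C-6/C-7 selectivity. The fallback sets out from 14 and fixes the enolate position before the aldehyde exists. Chemoselective reduction of the aldehyde with NaBH(OAc)3 should give the hydroxy ketone F1. Me3SiCl/NaI/Et3N in MeCN (thermodynamic conditions) should give the tetrasubstituted C-5/C-6 enol silane carrying a primary TMS ether F2. Swern oxidation, which converts a primary TMS ether directly into the aldehyde, should give the enol silane aldehyde F3. BF3·OEt2 in CH2Cl2 at −78 °C then closes C-6–C-7 by an intramolecular Mukaiyama aldol addition (open transition state, 1,3-anti to the C-9 silyloxy group) and rejoins the route at 15.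

2. Step 2 (desymmetrising vinyl addition). The process at risk is poor discrimination between the two enone arms, or a second addition to the remaining enone. The fallback sets out from 3 and desymmetrises by reduction instead. Copper hydride conjugate reduction (Cu(OAc)2, the DTBM-SEGPHOS enantiomer that gives the R product, (EtO)2MeSiH, t-BuOH) should give the enone F4. Addition of (CH2=CH)2CuLi trans to the isopropyl group with MeI/HMPA trapping of the enolate should give the saturated ketone F5. Ozonolysis gives the aldehyde F6, the methallylboration of step 5 gives the diol F7 and Et3SiOTf gives the bis-silyl ether F8. Kinetic deprotonation at C-7 with LiN(iPr)2 and oxidation with the oxaziridine of step 7 rejoins the route at 12.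

3. Step 5 (methallylboration). The process at risk is poor facial selectivity at C-1, because the reagent works against the substrate bias. The fallback sets out from 8 and sets C-1 by a directed reduction. Unselective Barbier addition (In, 3-bromo-2-methylpropene, THF/H2O) should give the C-1 epimer mixture F9. Dess–Martin periodinane (NaHCO3 buffer) should give the β-hydroxy ketone F10. Evans–Saksena reduction with Me4NBH(OAc)3 in MeCN/AcOH, with hydride delivered from the C-9 hydroxyl, should give the 1,3-anti diol and rejoins the route at 9.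

**Further compounds**

F1 | step 10 | 7-hydroxy-3-methyl-4-[(1S)-3-methyl-1-(triethylsilyloxy)but-3-en-1-yl]-5-isopropyl-5-(triethylsilyloxy)heptan-2-one | CC(=O)[C@H](C)[C@@H]([C@@H](O[Si](CC)(CC)CC)CC(C)=C)[C@](O[Si](CC)(CC)CC)(C(C)C)CCO
F2 | step 10 | C-5/C-6 trimethylsilyl enol ether of F1 with primary O-TMS | CC(O[Si](C)(C)C)=C(C)[C@@H]([C@@H](O[Si](CC)(CC)CC)CC(C)=C)[C@](O[Si](CC)(CC)CC)(C(C)C)CCO[Si](C)(C)C
F3 | step 10 | C-5/C-6 trimethylsilyl enol ether of keto aldehyde 14 | CC(O[Si](C)(C)C)=C(C)[C@@H]([C@@H](O[Si](CC)(CC)CC)CC(C)=C)[C@](O[Si](CC)(CC)CC)(C(C)C)CC=O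
F4 | step 2 | (R)-4-hydroxy-4-isopropylcyclohex-2-en-1-one | O=C1CC[C@@](O)(C(C)C)C=C1
F5 | step 2 | 3-ethenyl-4-hydroxy-2-methyl-4-isopropylcyclohexan-1-one (vinyl cis to OH, trans to CH3) | O=C1CC[C@@](O)(C(C)C)[C@H](C=C)[C@H]1C
F6 | step 2 | 6-hydroxy-2-methyl-3-oxo-6-isopropylcyclohexane-1-carbaldehyde | O=C1CC[C@@](O)(C(C)C)[C@H](C=O)[C@H]1C
F7 | step 2 | 4-hydroxy-3-[(1S)-1-hydroxy-3-methylbut-3-en-1-yl]-2-methyl-4-isopropylcyclohexan-1-one | O=C1CC[C@@](O)(C(C)C)[C@H]([C@@H](O)CC(C)=C)[C@H]1C
F8 | step 2 | bis(triethylsilyl) ether of F7 | O=C1CC[C@@](O[Si](CC)(CC)CC)(C(C)C)[C@H]([C@@H](O[Si](CC)(CC)CC)CC(C)=C)[C@H]1C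
F9 | step 5 | C-1 epimer mixture of 9 | O=C1C=C[C@@](O)(C(C)C)[C@H](C(O)CC(C)=C)[C@H]1C
F10 | step 5 | 4-hydroxy-6-methyl-5-(3-methylbut-3-enoyl)-4-isopropylcyclohex-2-en-1-one | O=C1C=C[C@@](O)(C(C)C)[C@H](C(=O)CC(C)=C)[C@H]1C
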